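## Retrosynthetic overview
- Argophyllone B comes from a late peripheral epoxidation of the E-1(10)-alkene, preceded by a Nef unmasking of the C3 ketone from a nitro group.
- The ten-membered carbocycle comes from a CO2-extruding ring contraction of a 13-membered cyclic allyl alkyl carbonate. This step forms C2–C3 from an internal nitronate and a π-allylpalladium unit.
- The 13-membered ring and the trans α-methylene-γ-lactone form together (C6–C7) by CrCl2/LiI umpolung of a vinyl epoxide onto the C6 aldehyde.
- The open chain comes from organocatalytic nitromethane addition (C4), a carbonate tether (C2–O/C15–O) and a sulfur-ylide epoxidation (C7–C8).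
- Ring order: temporary oxirane, then 13-membered carbonate and γ-lactone together, then ten-membered carbocycle, then final oxirane.

Numbering used (germacrane):
- C1/C10 carry the epoxide, and C10 bears the C14 methyl.
- C3 is the ketone. C4 bears C15H2OH.
- C6 carries the lactone oxygen. C7 bears C11(=C13H2)–C12(=O). C8 carries the angelate.

Assumption: 1, 3, 6, 10 and 14 are bought. The chiral sulfide and the prolinol catalyst are treated as reagents.

## Route

**Step 1**
Reactants: 1 (E)-3-methylpent-2-en-4-yn-1-ol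
Product: 2 (E)-5-hydroxy-3-methylpent-3-enal
Conditions: [CpRu(MeCN)3]PF6 (3 mol %), 5,5'-bis(trifluoromethyl)-2,2'-bipyridine (3 mol %), NMP/H2O 4:1, 25 °C
Reagents that add atoms: water, O
Why: Ruthenium-vinylidene anti-Markovnikov alkyne hydration runs at neutral pH, so the skipped enal does not conjugate and the E-alkene (C9 trans to C2) is kept; no stereocentre is formed.

**Step 2**
Reactants: 2 (E)-5-hydroxy-3-methylpent-3-enal; 3 methyl 2-(bromomethyl)acrylate
Product: 5 methyl 2-[(2R,3R)-3-[(2E)-4-hydroxy-2-methylbut-2-en-1-yl]oxiran-2-yl]prop-2-enoate (trans-epoxide, 7R,8R), via sulfonium bromide 4 (not isolated)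
Conditions: (2S,5S)-2,5-dimethylthiolane (1.1 equiv), 3, acetone, 23 °C; then 2, Cs2CO3, MeCN, −20 °C
Reagents that add atoms: none
Why: In this asymmetric sulfur-ylide (Corey–Chaykovsky type) epoxidation the C2-symmetric sulfide fixes the ylide face and anti-betaine closure gives the trans-epoxide, which sets C8 (R); the minor cis isomer is removed by chromatography.

**Step 3**
Reactants: 5 vinyl epoxide alcohol; 6 (Z)-but-2-ene-1,4-diol
Product: 8 (2Z)-4-hydroxybut-2-en-1-yl (2E)-4-[(2R,3R)-3-(3-methoxy-3-oxoprop-1-en-2-yl)oxiran-2-yl]-3-methylbut-2-en-1-yl carbonate, via 4-nitrophenyl carbonate 7 (not isolated)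
Conditions: 4-NO2C6H4OCOCl, pyridine, CH2Cl2, 0 °C; then 6 (5 equiv), 23 °C
Reagents that add atoms: 4-nitrophenyl chloroformate, O=C(Cl)Oc1ccc(cc1)[N+](=O)[O-]
Why: Stepwise mixed-carbonate formation, with excess diol to give the mono-adduct, makes a carbonate that later serves as C15–O protection, tether, leaving group and latent base; no stereocentre is touched.

**Step 4**
Reactants: 8 mixed carbonate alcohol
Product: 9 (2E)-4-oxobut-2-en-1-yl (2E)-4-[(2R,3R)-3-(3-methoxy-3-oxoprop-1-en-2-yl)oxiran-2-yl]-3-methylbut-2-en-1-yl carbonate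
Conditions: MnO2 (15 equiv), CH2Cl2, 23 °C
Reagents that add atoms: none
Why: MnO2 allylic oxidation touches only the free allylic alcohol, and the first-formed Z-enal relaxes to the E-enal under the conditions.

**Step 5**
Reactants: 9 E-enal; 10 nitromethane
Product: 11 (2R)-2-(nitromethyl)-4-oxobutyl (2E)-4-[(2R,3R)-3-(3-methoxy-3-oxoprop-1-en-2-yl)oxiran-2-yl]-3-methylbut-2-en-1-yl carbonate (4R,7R,8R)
Conditions: (S)-α,α-diphenylprolinol trimethylsilyl ether (10 mol %), PhCO2H (10 mol %), 10 (5 equiv), MeOH, 23 °C
Reagents that add atoms: none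
Why: In this iminium-catalysed Michael addition (Hayashi–Jørgensen catalyst) the CPh2OTMS group blocks one face of the E-iminium ion, so nitromethane adds to the open face, sets C4 and brings in C3.

**Step 6**
Reactants: 11 nitro aldehyde vinyl epoxide
Product: 13 (4R,6R,7R,8R)-13-membered cyclic carbonate (ring C6-C5-C4-C15-O-C(=O)-O-C2-C1=C10-C9-C8-C7) carrying the trans-fused 6,12-α-methylene-γ-lactone, free 8-OH and 4-CH2NO2, via dihydroxy ester 12 (not isolated)
Conditions: CrCl2 (6 equiv), LiI (2 equiv), THF, 2 mM (syringe pump), 23 °C; aq NH4Cl; then PPTS (cat.), CH2Cl2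
Reagents that add atoms: none
Why: Iodide opens the vinyl epoxide SN2'; divalent chromium gives the allylchromium alkoxide, which adds in a Nozaki–Hiyama allylation through a chair transition state (anti, giving the trans lactone), attacking C7 anti to the C9 chain in the A(1,3)-minimised conformer, which sets C6 and C7 from C8; the less hindered trans 6,12-lactone closes in preference to the cis 8,12-lactone.

**Step 7**
Reactants: 13 macrocyclic alcohol; 14 angelic acid
Product: 16 (4R,6R,7S,8R)-8-angelate of 13, via mixed anhydride 15 (not isolated)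
Conditions: 14, 2,4,6-Cl3C6H2COCl, Et3N, toluene, 23 °C; then 13, DMAP (cat.), 70 °C
Reagents that add atoms: none
Why: Yamaguchi esterification acylates the only free hydroxyl with retention at C8 and without Z-to-E isomerisation of the angelate.

**Step 8**
Reactants: 16 13-membered cyclic carbonate
Product: 17 (4R,6R,7S,8R)-3-nitro-15-hydroxy-8-angeloyloxygermacra-1(10)E,11(13)-dien-6,12-olide (C3 epimers)
Conditions: Pd2(dba)3 (5 mol %), dppe (12 mol %), THF, 1 mM (slow addition), 45 °C
Reagents that add atoms: none
Why: Proposed new method: zerovalent palladium ionises the only allylic C–O bond (C2–O), the ring-bound monoalkyl carbonate loses CO2, and the resulting C15 alkoxide deprotonates the neighbouring CH2NO2 through a six-membered transition state; the resulting nitronate/π-allylpalladium zwitterion collapses at the primary terminus C2, so the unstrained 13-membered ring contracts irreversibly to the ten-membered carbocycle with the E-alkene kept and C15–OH freed; the closest known reaction types are the neutral decarboxylative Tsuji–Trost allylation of nitroalkanes with open-chain allyl alkyl carbonates and zwitterionic π-allyl macrocyclisations.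

**Step 9**
Reactants: 17 nitro compound
Product: 18 (4S,6R,7S,8R)-15-hydroxy-3-oxo-8-angeloyloxygermacra-1(10)E,11(13)-dien-6,12-olide
Conditions: TiCl3 (aq, 6 equiv), NH4OAc, THF/H2O, 23 °C
Reagents that add atoms: water, O
Why: In this reductive Nef reaction (McMurry conditions) trivalent titanium reduces the nitro group to the imine, which hydrolyses at about pH 6, so C4 is not epimerised, the β,γ-alkene does not conjugate and no free nitronate can attack the methylene lactone.

**Step 10**
Reactants: 18 dienone
Product: 19 Argophyllone B (1R,4S,6R,7S,8R,10R)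
Conditions: DMDO, acetone/CH2Cl2, −30 °C
Reagents that add atoms: dimethyldioxirane, CC1(C)OO1
Why: Neutral electrophilic epoxidation takes only the electron-rich trisubstituted alkene, and peripheral attack on the outer face of the E-cyclodecene conformer fixed by the trans lactone gives the trans 1,10-epoxide without base, so the β,γ-epoxy ketone survives.

## Compound list
1 | (E)-3-methylpent-2-en-4-yn-1-ol | C#C/C(C)=C/CO | starting material
2 | (E)-5-hydroxy-3-methylpent-3-enal | O=CC/C(C)=C/CO | intermediate
3 | methyl 2-(bromomethyl)acrylate | C=C(CBr)C(=O)OC | starting material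
4 | 1-[2-(methoxycarbonyl)prop-2-enyl]-(2S,5S)-2,5-dimethylthiolan-1-ium bromide | C[C@H]1CC[C@H](C)[S+]1CC(=C)C(=O)OC.[Br-] | intermediate
5 | methyl 2-[(2R,3R)-3-[(2E)-4-hydroxy-2-methylbut-2-en-1-yl]oxiran-2-yl]prop-2-enoate | OC/C=C(C)/C[C@H]1O[C@@H]1C(=C)C(=O)OC | intermediate
6 | (Z)-but-2-ene-1,4-diol | OC/C=C\CO | starting material
7 | 4-nitrophenyl carbonate of 5 | O=C(Oc1ccc([N+](=O)[O-])cc1)OC/C=C(C)/C[C@H]1O[C@@H]1C(=C)C(=O)OC | intermediate
8 | mixed carbonate alcohol | OC/C=C\COC(=O)OC/C=C(C)/C[C@H]1O[C@@H]1C(=C)C(=O)OC | intermediate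
9 | mixed carbonate E-enal | O=C/C=C/COC(=O)OC/C=C(C)/C[C@H]1O[C@@H]1C(=C)C(=O)OC | intermediate
10 | nitromethane | C[N+](=O)[O-] | starting material
11 | (4R,7R,8R)-nitro aldehyde vinyl epoxide | O=CC[C@H](C[N+](=O)[O-])COC(=O)OC/C=C(C)/C[C@H]1O[C@@H]1C(=C)C(=O)OC | intermediate
12 | 13-membered carbonate, 6,8-diol methyl ester | C=C(C(=O)OC)[C@H]1[C@H](O)C[C@H](C[N+](=O)[O-])COC(=O)OC/C=C(C)/C[C@H]1O | intermediate
13 | 13-membered carbonate, 6,12-lactone, 8-OH | C=C1C(=O)O[C@@H]2C[C@H](C[N+](=O)[O-])COC(=O)OC/C=C(C)/C[C@@H](O)[C@@H]12 | intermediate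
14 | angelic acid | C/C=C(/C)C(=O)O | starting material
15 | angelic 2,4,6-trichlorobenzoic anhydride | C/C=C(/C)C(=O)OC(=O)c1c(Cl)cc(Cl)cc1Cl | intermediate
16 | 13-membered carbonate, 8-angelate | C=C1C(=O)O[C@@H]2C[C@H](C[N+](=O)[O-])COC(=O)OC/C=C(C)/C[C@@H](OC(=O)/C(C)=C\C)[C@@H]12 | intermediate
17 | ten-membered 3-nitro compound (C3 epimers) | C=C1C(=O)O[C@@H]2C[C@@H](CO)C([N+](=O)[O-])C/C=C(C)/C[C@@H](OC(=O)/C(C)=C\C)[C@@H]12 | intermediate
18 | 3-oxo-1(10)E-ene | C=C1C(=O)O[C@@H]2C[C@@H](CO)C(=O)C/C=C(C)/C[C@@H](OC(=O)/C(C)=C\C)[C@@H]12 | intermediate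
19 | Argophyllone B | C=C1C(=O)O[C@@H]2C[C@@H](CO)C(=O)C[C@H]3O[C@]3(C)C[C@@H](OC(=O)/C(C)=C\C)[C@@H]12 | target

Total steps: 10. Longest linear sequence: 10 (1 to 19).

## Steps most likely to fail

**Step 8 (new ring contraction).**
The risks are closure strain, O-allylation, and nitronate addition to the methylene lactone. The fallback makes the same two C–C bonds in the opposite order, using known reactions only. It sets out from 1 and comes back at 18.

Compound 1 is activated as its 4-nitrophenyl carbonate F1 and coupled with 6 to the mixed carbonate alcohol F2. MnO2 then gives the enal F3, and the organocatalytic nitromethane addition of step 5 gives the nitro aldehyde F4. This open-chain allyl alkyl carbonate undergoes the known neutral decarboxylative Tsuji–Trost allylation (Pd(PPh3)4, THF) to the nitro lactol F5.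

MeOH/PPTS converts F5 to the cyclic methyl acetal F6, which masks C6 and C15 together. Buffered TiCl3 gives the ketone F7. The hydration of step 1 gives the aldehyde F8, and the ylide epoxidation of step 2 (with 4) gives the vinyl epoxide F9. MgBr2·OEt2 followed by 15 gives the bromide angelate F10, and aqueous AcOH frees the lactol F11. CrCl2 in THF at high dilution then closes the ten-membered ring directly in a Nozaki–Hiyama allylation, and lactonisation delivers 18.

**Step 6 (macrocyclisation, stereocontrol, nitro group next to divalent chromium).**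
The fallback sets out from 11 and comes back at 13. LiBr/AcOH opens the epoxide SN2' to the isolated bromohydrin F12. This is cyclised by a chromium-free aqueous Barbier reaction (indium powder, THF/H2O, high dilution), followed by PPTS lactonisation and separation of the trans-lactone 13.

**Step 9 (Nef reaction on a polyfunctional substrate).**
The fallback sets out from 17 and comes back at 19. TMSCl/Et3N gives the bis-silylated silyl nitronate F13. mCPBA (2.5 equiv, CH2Cl2, 0 °C) performs the known oxidative cleavage of the silyl nitronate to the ketone and epoxidises the 1(10)-alkene in the same pot. Aqueous work-up removes the C15 silyl ether.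

## Further compounds
F1 | step 8 | 4-nitrophenyl (E)-3-methylpent-2-en-4-ynyl carbonate | C#C/C(C)=C/COC(=O)Oc1ccc([N+](=O)[O-])cc1
F2 | step 8 | (Z)-4-hydroxybut-2-enyl (E)-3-methylpent-2-en-4-ynyl carbonate | C#C/C(C)=C/COC(=O)OC/C=C\CO
F3 | step 8 | (E)-4-oxobut-2-enyl (E)-3-methylpent-2-en-4-ynyl carbonate | C#C/C(C)=C/COC(=O)OC/C=C/C=O
F4 | step 8 | (R)-2-(nitromethyl)-4-oxobutyl (E)-3-methylpent-2-en-4-ynyl carbonate | C#C/C(C)=C/COC(=O)OC[C@@H](C[N+](=O)[O-])CC=O
F5 | step 8 | nitro lactol (4-substituted tetrahydrofuran-2-ol) | OC1C[C@@H](CO1)C([N+](=O)[O-])C/C=C(C)/C#C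
F6 | step 8 | nitro cyclic methyl acetal | COC1C[C@@H](CO1)C([N+](=O)[O-])C/C=C(C)/C#C
F7 | step 8 | keto enyne acetal | COC1C[C@@H](CO1)C(=O)C/C=C(C)/C#C
F8 | step 8 | keto aldehyde acetal | COC1C[C@@H](CO1)C(=O)C/C=C(C)/CC=O
F9 | step 8 | keto vinyl epoxide acetal | COC1C[C@@H](CO1)C(=O)C/C=C(C)/C[C@H]2O[C@@H]2C(=C)C(=O)OC
F10 | step 8 | (Z)-allylic bromide 8-angelate acetal | COC1C[C@@H](CO1)C(=O)C/C=C(C)/C[C@@H](OC(=O)/C(C)=C\C)/C=C(\CBr)C(=O)OC
F11 | step 8 | (Z)-allylic bromide 8-angelate lactol | OC1C[C@@H](CO1)C(=O)C/C=C(C)/C[C@@H](OC(=O)/C(C)=C\C)/C=C(\CBr)C(=O)OC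
F12 | step 6 | (Z)-bromohydrin of 11 | O=CC[C@H](C[N+](=O)[O-])COC(=O)OC/C=C(C)/C[C@@H](O)/C=C(\CBr)C(=O)OC
F13 | step 9 | 15-O-TMS trimethylsilyl nitronate of 17 | C=C1C(=O)O[C@@H]2C[C@@H](CO[Si](C)(C)C)C(=[N+]([O-])O[Si](C)(C)C)C/C=C(C)/C[C@@H](OC(=O)/C(C)=C\C)[C@@H]12
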